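**Retrosynthetic overview**
- The nitrogen ring is closed last: the C3–N bond (which sets 3S) is made from an allyl arene and acetonitrile, and the resulting nitrilium closes C1–C8a para to the free 6-OH.
- The allyl group comes from an aryl chloride (Suzuki allylation); the 6-OH comes from thiolate mono-demethylation of a symmetric 2,6-dimethoxyaryl unit.
- The biaryl bond is a Negishi coupling of 4-chloro-2,6-dimethoxyphenylzinc (directed metalation) with a 5-bromonaphthyl acetate.
- The naphthalene is built first: Wittig olefination of 2-bromo-5-methoxybenzaldehyde, then acylative benzannulation.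
- Ring order: second naphthalene ring, then biaryl, then dihydroisoquinoline ring.

Assumption: the target SMILES defines no configuration at the biaryl axis, so the axis is left uncontrolled and only C3 (S) is set.
Assumption: the enantiomer of the cobalt catalyst that gives 3S is identified from the first run, and the route is written for it.

**Step 1**
Reactants: 1 crotonic acid; 2 triphenylphosphine hydrobromide
Product: 3 (1-carboxypropan-2-yl)triphenylphosphonium bromide (racemic)
Conditions: neat, 130 °C, 3 h; triturate with acetone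
Reagents that add atoms: none
Why: Phospha-Michael addition of PPh3 to the acid-activated enoic acid, the HBr salt supplying both the proton and the counter-ion.

**Step 2**
Reactants: 3 (1-carboxypropan-2-yl)triphenylphosphonium bromide; 4 2-bromo-5-methoxybenzaldehyde
Product: 6 4-(2-bromo-5-methoxyphenyl)-3-methylbut-3-enoic acid (E/Z mixture), via ylide carboxylate 5 (not isolated)
Conditions: NaN(SiMe3)2 (2.1 equiv), THF, −78 → 0 °C; then 4, 0 °C → rt; 1 M HCl
Reagents that add atoms: none
Why: Wittig olefination of a non-stabilised ylide with an aryl aldehyde; two equivalents of base make the carboxylate ylide, and the aryl bromide is inert.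

**Step 3**
Reactants: 6 4-(2-bromo-5-methoxyphenyl)-3-methylbut-3-enoic acid
Product: 9 5-bromo-8-methoxy-3-methylnaphthalen-1-yl acetate, via mixed anhydride 7 (not isolated), via free naphthol 8 (not isolated)
Conditions: Ac2O, NaOAc, 140 °C, 6 h
Reagents that add atoms: acetic anhydride, CC(=O)OC(C)=O
Why: Intramolecular Friedel–Crafts acylation of the mixed anhydride (Fittig–Erdmann/Stobbe-type naphthol ring closure) at the only free ortho position, bromine blocking the other, then enolisation and O-acetylation; the E/Z acids converge through the conjugated isomer under hot acetate.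

**Step 4**
Reactants: 10 1-chloro-3,5-dimethoxybenzene; 9 5-bromo-8-methoxy-3-methylnaphthalen-1-yl acetate
Product: 13 5-(4-chloro-2,6-dimethoxyphenyl)-8-methoxy-3-methylnaphthalen-1-yl acetate, via aryllithium 11 (not isolated), via arylzinc chloride 12 (not isolated)
Conditions: 10, n-BuLi (1.05 equiv), THF, −20 → 0 °C, 1.5 h; ZnCl2 (1.1 equiv), 0 °C → rt; then 9 (0.8 equiv), Pd(OAc)2 (2 mol%), SPhos (2-dicyclohexylphosphino-2′,6′-dimethoxybiphenyl, 4 mol%), THF, 40 °C
Reagents that add atoms: none
Why: Directed ortho-metalation between the two cooperating methoxy groups (lithium para to chlorine, so no benzyne), transmetalation to zinc and Negishi coupling; zerovalent palladium inserts into C–Br far faster than C–Cl at 40 °C, and the arylzinc tolerates the aryl acetate.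

**Step 5**
Reactants: 13 5-(4-chloro-2,6-dimethoxyphenyl)-8-methoxy-3-methylnaphthalen-1-yl acetate
Product: 15 5-(4-chloro-2-hydroxy-6-methoxyphenyl)-8-methoxy-3-methylnaphthalen-1-ol (racemic axis), via sodium naphthoxide 14 (not isolated)
Conditions: NaSEt (4 equiv), DMF, 130 °C, 3 h; 1 M HCl
Reagents that add atoms: none
Why: Thiolate SN2 O-demethylation; the acetate is cleaved first to a naphthoxide that shields the peri methoxy group (its loss would need a naphthalenediolate dianion), and the first demethylation on the central ring gives a phenoxide that stops the second.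

**Step 6**
Reactants: 15 5-(4-chloro-2-hydroxy-6-methoxyphenyl)-8-methoxy-3-methylnaphthalen-1-ol
Product: 16 5-[2-hydroxy-6-methoxy-4-(prop-2-en-1-yl)phenyl]-8-methoxy-3-methylnaphthalen-1-ol
Conditions: allylboronic acid pinacol ester (1.5 equiv), Pd(OAc)2 (3 mol%), XPhos (2-dicyclohexylphosphino-2′,4′,6′-triisopropylbiphenyl, 6 mol%), K3PO4 (4 equiv), degassed THF/H2O 10:1, 65 °C, 12 h
Reagents that add atoms: allylboronic acid pinacol ester, C=CCB1OC(C)(C)C(C)(C)O1
Why: Suzuki–Miyaura allylation of an aryl chloride with a bulky biarylphosphine ligand; unprotected chlorophenols are competent partners under phosphate base.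

**Step 7**
Reactants: 16 5-[2-hydroxy-6-methoxy-4-(prop-2-en-1-yl)phenyl]-8-methoxy-3-methylnaphthalen-1-ol
Product: 18 (3S)-7-(4-hydroxy-5-methoxy-7-methylnaphthalen-1-yl)-8-methoxy-1,3-dimethyl-3,4-dihydroisoquinolin-6-ol, via nitrilium ion 17 (not isolated)
Conditions: trans-N,N′-bis(3,5-di-tert-butylsalicylidene)-1,2-cyclohexanediaminocobalt, C36H52CoN2O2 (divalent cobalt, 5 mol%; enantiomer matched to the required 3S configuration), N-fluoro-2,4,6-trimethylpyridinium tetrafluoroborate (1.5 equiv), PhSiH3 (1.2 equiv), dry MeCN (0.05 M), 3 Å sieves, −20 °C → rt; aq. NaHCO3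
Reagents that add atoms: acetonitrile, CC#N
Why: Proposed new method: an enantioselective cobalt-hydride hydrogen-atom-transfer/radical-polar-crossover Ritter amination intercepted by the arene, in which a trivalent cobalt hydride (from the divalent cobalt salen, the N-fluoropyridinium oxidant and PhSiH3) delivers H• to the terminal alkene carbon (Markovnikov), the secondary radical is held on the chiral salen as a tetravalent alkylcobalt whose diastereomers interconvert by Co–C homolysis, acetonitrile displaces cobalt with inversion from the faster-reacting diastereomer to form the C3–N bond and set 3S, and the N-alkylnitrilium then closes onto the ring carbon para to the free 6-OH and ortho to OMe (the site preferred by iminium-type electrophiles on 3-methoxyphenols), with the collidine released from the oxidant taking up the proton; the closest known reaction types are cobalt-salen hydrogen-atom-transfer hydroalkoxylation and Ritter-type hydroamidation of unactivated alkenes and the racemic sulfuric-acid Ritter cyclisation of allylbenzenes with nitriles to 3-methyl-3,4-dihydroisoquinolines.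

**Compound list**
1 | crotonic acid | C/C=C/C(=O)O | starting material
2 | triphenylphosphine hydrobromide | [Br-].c1ccc([PH+](c2ccccc2)c2ccccc2)cc1 | starting material
3 | (1-carboxypropan-2-yl)triphenylphosphonium bromide (racemic) | CC(CC(=O)O)[P+](c1ccccc1)(c1ccccc1)c1ccccc1.[Br-] | intermediate
4 | 2-bromo-5-methoxybenzaldehyde | COc1ccc(Br)c(C=O)c1 | starting material
5 | sodium 3-(triphenylphosphoranylidene)butanoate (ylide carboxylate) | CC(CC(=O)[O-])=P(c1ccccc1)(c1ccccc1)c1ccccc1.[Na+] | intermediate
6 | 4-(2-bromo-5-methoxyphenyl)-3-methylbut-3-enoic acid (E/Z mixture) | COc1ccc(Br)c(C=C(C)CC(=O)O)c1 | intermediate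
7 | acetic 4-(2-bromo-5-methoxyphenyl)-3-methylbut-3-enoic anhydride (mixed anhydride) | COc1ccc(Br)c(C=C(C)CC(=O)OC(C)=O)c1 | intermediate
8 | 5-bromo-8-methoxy-3-methylnaphthalen-1-ol | Cc1cc(O)c2c(OC)ccc(Br)c2c1 | intermediate
9 | 5-bromo-8-methoxy-3-methylnaphthalen-1-yl acetate | Cc1cc(OC(C)=O)c2c(OC)ccc(Br)c2c1 | intermediate
10 | 1-chloro-3,5-dimethoxybenzene | COc1cc(Cl)cc(OC)c1 | starting material
11 | (4-chloro-2,6-dimethoxyphenyl)lithium | [Li]c1c(OC)cc(Cl)cc1OC | intermediate
12 | (4-chloro-2,6-dimethoxyphenyl)zinc chloride | Cl[Zn]c1c(OC)cc(Cl)cc1OC | intermediate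
13 | 5-(4-chloro-2,6-dimethoxyphenyl)-8-methoxy-3-methylnaphthalen-1-yl acetate | Cc1cc(OC(C)=O)c2c(OC)ccc(-c3c(OC)cc(Cl)cc3OC)c2c1 | intermediate
14 | sodium 5-(4-chloro-2,6-dimethoxyphenyl)-8-methoxy-3-methylnaphthalen-1-olate | Cc1cc([O-])c2c(OC)ccc(-c3c(OC)cc(Cl)cc3OC)c2c1.[Na+] | intermediate
15 | 5-(4-chloro-2-hydroxy-6-methoxyphenyl)-8-methoxy-3-methylnaphthalen-1-ol | Cc1cc(O)c2c(OC)ccc(-c3c(O)cc(Cl)cc3OC)c2c1 | intermediate
16 | 5-[2-hydroxy-6-methoxy-4-(prop-2-en-1-yl)phenyl]-8-methoxy-3-methylnaphthalen-1-ol | Cc1cc(O)c2c(OC)ccc(-c3c(O)cc(CC=C)cc3OC)c2c1 | intermediate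
17 | N-[(2S)-1-[3-hydroxy-4-(4-hydroxy-5-methoxy-7-methylnaphthalen-1-yl)-5-methoxyphenyl]propan-2-yl]acetonitrilium tetrafluoroborate | Cc1cc(O)c2c(OC)ccc(-c3c(O)cc(C[C@H](C)[N+]#CC)cc3OC)c2c1.F[B-](F)(F)F | intermediate
18 | (3S)-7-(4-hydroxy-5-methoxy-7-methylnaphthalen-1-yl)-8-methoxy-1,3-dimethyl-3,4-dihydroisoquinolin-6-ol | COc1c2c(cc(O)c1-c1ccc(OC)c3c(O)cc(C)cc13)C[C@H](C)N=C2C | target

**Totals**
Total steps: 7. Longest linear sequence: 7 (steps 1 to 7; compound 10 enters at step 4 as purchased).

**Three steps most likely to fail**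

Step 7 (the proposed new step). Possible failures are low enantioselectivity, closure para to OMe instead of para to OH, oxidation of the free naphthol by the N–F oxidant, alkene isomerisation to the propenyl arene, or water trapping the nitrilium as the acetamide. The enantiomeric purity would be raised by crystallising a salt of 18 if needed. The fallback uses known chemistry, sets out from 16 and comes back at 18. Tsuji–Wacker oxidation of 16 (PdCl2, CuCl, O2, DMF/H2O) gives the arylacetone F1. Condensation with (S)-tert-butanesulfinamide and Ti(OEt)4 in THF gives the sulfinyl ketimine F2, which is reduced in the same flask with NaBH4 at −48 °C to the sulfinamide F3; the minor diastereomer is removed by chromatography. HCl in dioxane followed by aqueous work-up frees the (S)-amine F4. Selective N-acetylation (Ac2O, EtOAc/aq. NaHCO3) gives the acetamide F5, and Bischler–Napieralski cyclisation (POCl3, MeCN, reflux), again directed para to the free phenol, gives 18.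

Step 5 (mono-demethylation). Possible failures are loss of the naphthyl methyl ether or double demethylation. The fallback sets out from 9 and comes back at 15, and replaces the symmetric arene by one in which the two oxygens are already different. 3-Chloro-5-methoxyphenol F10 is protected (MOMCl, i-Pr2NEt, CH2Cl2) as 1-chloro-3-methoxy-5-(methoxymethoxy)benzene F11. Lithiation with n-BuLi between the two oxygen groups gives the aryllithium F12, which ZnCl2 converts to the arylzinc chloride F13. Negishi coupling with 9 under the step 4 catalyst gives the protected biaryl acetate F14, and HCl in MeOH at 50 °C removes both the methoxymethyl and acetyl groups to give 15.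

Step 4 (metalation and hindered Negishi coupling). Possible failures are a sluggish coupling at the peri-flanked naphthyl bromide or competing reaction at the aryl chloride. The fallback sets out from 12 and 4 and comes back at 13; it makes the biaryl bond on the unhindered benzaldehyde and annulates the naphthalene afterwards. Negishi coupling of 12 with 4 (Pd(OAc)2, SPhos, THF, rt) gives 2-(4-chloro-2,6-dimethoxyphenyl)-5-methoxybenzaldehyde F6. Wittig reaction with ylide 5 gives the butenoic acid F7. Heating with Ac2O/NaOAc at 140 °C takes it through the mixed anhydride F8 and the free naphthol F9 to 13, the ring closing at the only free ortho position.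

**Further compounds**
F1 | step 7 | 1-[3-hydroxy-4-(4-hydroxy-5-methoxy-7-methylnaphthalen-1-yl)-5-methoxyphenyl]propan-2-one | Cc1cc(O)c2c(OC)ccc(-c3c(O)cc(CC(C)=O)cc3OC)c2c1
F2 | step 7 | (S)-N-[1-[3-hydroxy-4-(4-hydroxy-5-methoxy-7-methylnaphthalen-1-yl)-5-methoxyphenyl]propan-2-ylidene]-2-methylpropane-2-sulfinamide | Cc1cc(O)c2c(OC)ccc(-c3c(O)cc(CC(C)=N[S@@](=O)C(C)(C)C)cc3OC)c2c1
F3 | step 7 | (S)-N-[(2S)-1-[3-hydroxy-4-(4-hydroxy-5-methoxy-7-methylnaphthalen-1-yl)-5-methoxyphenyl]propan-2-yl]-2-methylpropane-2-sulfinamide | Cc1cc(O)c2c(OC)ccc(-c3c(O)cc(C[C@H](C)N[S@@](=O)C(C)(C)C)cc3OC)c2c1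
F4 | step 7 | 5-[4-[(2S)-2-aminopropyl]-2-hydroxy-6-methoxyphenyl]-8-methoxy-3-methylnaphthalen-1-ol | Cc1cc(O)c2c(OC)ccc(-c3c(O)cc(C[C@H](C)N)cc3OC)c2c1
F5 | step 7 | N-[(2S)-1-[3-hydroxy-4-(4-hydroxy-5-methoxy-7-methylnaphthalen-1-yl)-5-methoxyphenyl]propan-2-yl]acetamide | Cc1cc(O)c2c(OC)ccc(-c3c(O)cc(C[C@H](C)NC(C)=O)cc3OC)c2c1
F6 | step 4 | 2-(4-chloro-2,6-dimethoxyphenyl)-5-methoxybenzaldehyde | COc1ccc(-c2c(OC)cc(Cl)cc2OC)c(C=O)c1
F7 | step 4 | 4-[2-(4-chloro-2,6-dimethoxyphenyl)-5-methoxyphenyl]-3-methylbut-3-enoic acid (E/Z mixture) | COc1ccc(-c2c(OC)cc(Cl)cc2OC)c(C=C(C)CC(=O)O)c1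
F8 | step 4 | acetic 4-[2-(4-chloro-2,6-dimethoxyphenyl)-5-methoxyphenyl]-3-methylbut-3-enoic anhydride | COc1ccc(-c2c(OC)cc(Cl)cc2OC)c(C=C(C)CC(=O)OC(C)=O)c1
F9 | step 4 | 5-(4-chloro-2,6-dimethoxyphenyl)-8-methoxy-3-methylnaphthalen-1-ol | Cc1cc(O)c2c(OC)ccc(-c3c(OC)cc(Cl)cc3OC)c2c1
F10 | step 5 | 3-chloro-5-methoxyphenol | COc1cc(O)cc(Cl)c1
F11 | step 5 | 1-chloro-3-methoxy-5-(methoxymethoxy)benzene | COCOc1cc(Cl)cc(OC)c1
F12 | step 5 | [4-chloro-2-methoxy-6-(methoxymethoxy)phenyl]lithium | [Li]c1c(OC)cc(Cl)cc1OCOC
F13 | step 5 | [4-chloro-2-methoxy-6-(methoxymethoxy)phenyl]zinc chloride | Cl[Zn]c1c(OC)cc(Cl)cc1OCOC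
F14 | step 5 | 5-[4-chloro-2-methoxy-6-(methoxymethoxy)phenyl]-8-methoxy-3-methylnaphthalen-1-yl acetate | Cc1cc(OC(C)=O)c2c(OC)ccc(-c3c(OC)cc(Cl)cc3OCOC)c2c1
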